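**Retrosynthetic overview**

- The target is 5-methylresorcinol carrying at C4 (between the C3 hydroxyl and the C5 methyl) an acyclic C1'–C11' chain with E alkenes at C2'=C3' and C6'=C7' and an (S)-C10' carbinol beside the C11' tertiary carbinol. No ring is formed in the route; the benzene ring arrives with 2,4-dihydroxy-6-methylbenzaldehyde.
- Last operations: acid removes the two phenol methoxymethyl ethers and a C11' silyl ether; before that, an oxazaborolidine reduction of the C10' ketone sets the only stereocentre.
- Key feature: the E-C6'=C7' alkene lies gamma,delta to the C10' carbonyl of an alpha-hydroxy ketone (C10' C=O, C11' C(CH3)2OH). The C8'–C9' bond is therefore cut by a ketal Claisen rearrangement of the C6' isopropenyl carbinol with 3,3-dimethoxy-2-methylbutan-2-ol.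
- The C6' carbinol comes from the C6' aldehyde and isopropenylmagnesium bromide; the aldehyde comes from an orthoacetate Claisen rearrangement of the C2' isopropenyl carbinol (C4'–C5' bond, E-C2'=C3') and ester reduction.
- The C2' carbinol comes from the arylacetaldehyde, reached from the bis-protected benzaldehyde by methylenation, hydroboration–oxidation and alcohol oxidation, all of which the methoxymethyl ethers tolerate.

Key step: step 10

Remark: 3,3-dimethoxy-2-methylbutan-2-ol is taken as not stocked and is made in step 9; carbinols 8 and 15 are used racemic because both stereocentres disappear in the Claisen steps.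

**Route**

Step 1
Reactants: 1 2,4-dihydroxy-6-methylbenzaldehyde
Product: 2 2,4-bis(methoxymethoxy)-6-methylbenzaldehyde
Conditions: NaH (2.6 equiv), MOMCl (2.5 equiv), DMF, 0 °C → rt
Reagents that add atoms: chloromethyl methyl ether, COCCl
Why: Williamson-type O-alkylation of both phenoxides; NaH breaks the hydrogen bond of the ortho hydroxyl to the aldehyde so that both oxygens should be capped.

Step 2
Reactants: 2 2,4-bis(methoxymethoxy)-6-methylbenzaldehyde
Product: 3 2-ethenyl-1,5-bis(methoxymethoxy)-3-methylbenzene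
Conditions: Ph3PCH3Br, KOtBu, THF, 0 °C → rt
Reagents that add atoms: methyltriphenylphosphonium bromide, C[P+](c1ccccc1)(c1ccccc1)c1ccccc1.[Br-]
Why: Wittig methylenation with the small non-stabilised ylide, which should reach even this di-ortho-substituted aldehyde and is basic only, so the acetals are safe.

Step 3
Reactants: 3 2-ethenyl-1,5-bis(methoxymethoxy)-3-methylbenzene
Product: 5 2-[2,4-bis(methoxymethoxy)-6-methylphenyl]ethan-1-ol, via alkylborane 4 (not isolated)
Conditions: 9-BBN (9-borabicyclo[3.3.1]nonane, 1.5 equiv), THF, 0 °C → 50 °C; then 3 M aq NaOH, 30% H2O2, 0 °C → rt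
Reagents that add atoms: hydrogen peroxide, OO
Why: Anti-Markovnikov hydroboration of the styrene by the bulky borane at the terminal carbon, followed by alkaline peroxide oxidation of the C–B bond, should give the primary alcohol under conditions harmless to the aryl acetals.

Step 4
Reactants: 5 2-[2,4-bis(methoxymethoxy)-6-methylphenyl]ethan-1-ol
Product: 6 [2,4-bis(methoxymethoxy)-6-methylphenyl]acetaldehyde
Conditions: Dess–Martin periodinane (1.2 equiv), CH2Cl2, 0 °C → rt; aq Na2S2O3/NaHCO3 work-up; used at once
Reagents that add atoms: none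
Why: Dess–Martin oxidation stops at the aldehyde under nearly neutral conditions, which suits an enolisable arylacetaldehyde that is carried on without storage.

Step 5
Reactants: 6 [2,4-bis(methoxymethoxy)-6-methylphenyl]acetaldehyde; 7 isopropenylmagnesium bromide
Product: 8 rac-1-[2,4-bis(methoxymethoxy)-6-methylphenyl]-3-methylbut-3-en-2-ol
Conditions: 7 (1.5 equiv), LaCl3·2LiCl (0.3 equiv), THF, −78 → 0 °C; aq NH4Cl
Reagents that add atoms: none
Why: Grignard 1,2-addition to the aldehyde, with the lanthanum salt raising carbonyl electrophilicity so that addition should outrun enolisation of the acidic benzylic position; the new C2' stereocentre is racemic and is erased in step 6.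

Step 6
Reactants: 8 rac-1-[2,4-bis(methoxymethoxy)-6-methylphenyl]-3-methylbut-3-en-2-ol; 9 triethyl orthoacetate
Product: 12 ethyl (4E)-6-[2,4-bis(methoxymethoxy)-6-methylphenyl]-4-methylhex-4-enoate, via mixed orthoester 10 (not isolated), via ketene acetal 11 (not isolated)
Conditions: 9 (7 equiv), EtCO2H (0.1 equiv), 140 °C, EtOH distilled off
Reagents that add atoms: none
Why: Johnson orthoester Claisen rearrangement; the chair with the arylmethyl group pseudo-equatorial (an axial one would clash with the ethoxy group on the ketene acetal carbon) should give the E-C2'=C3' alkene, and the anhydrous weak acid spares the acetals.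

Step 7
Reactants: 12 ethyl (4E)-6-[2,4-bis(methoxymethoxy)-6-methylphenyl]-4-methylhex-4-enoate
Product: 14 (4E)-6-[2,4-bis(methoxymethoxy)-6-methylphenyl]-4-methylhex-4-enal, via aluminium hemiacetal 13 (not isolated)
Conditions: iBu2AlH (1.1 equiv), CH2Cl2, −78 °C; MeOH, then aq KNaC4H4O6
Reagents that add atoms: none
Why: Partial reduction of an unhindered ester; the tetrahedral aluminium hemiacetal persists at −78 °C and releases the aldehyde only on hydrolytic work-up.

Step 8
Reactants: 14 (4E)-6-[2,4-bis(methoxymethoxy)-6-methylphenyl]-4-methylhex-4-enal; 7 isopropenylmagnesium bromide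
Product: 15 rac-(6E)-8-[2,4-bis(methoxymethoxy)-6-methylphenyl]-2,6-dimethylocta-1,6-dien-3-ol
Conditions: 7 (1.3 equiv), THF, −78 → 0 °C; aq NH4Cl
Reagents that add atoms: none
Why: Grignard 1,2-addition to an unhindered aliphatic aldehyde; the C6' carbinol is formed racemic on purpose, since step 10 destroys this stereocentre.

Step 9
Reactants: 16 3-hydroxy-3-methylbutan-2-one
Product: 17 3,3-dimethoxy-2-methylbutan-2-ol
Conditions: HC(OMe)3 (1.5 equiv), MeOH, TsOH·H2O (1 mol %), rt; NaOMe quench; distillation
Reagents that add atoms: trimethyl orthoformate, COC(OC)OC; methanol, CO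
Why: Acid-catalysed ketalisation driven by the orthoformate as water scavenger; the tertiary hydroxyl does not interfere.

Step 10
Reactants: 15 rac-(6E)-8-[2,4-bis(methoxymethoxy)-6-methylphenyl]-2,6-dimethylocta-1,6-dien-3-ol; 17 3,3-dimethoxy-2-methylbutan-2-ol
Product: 20 (6E,10E)-12-[2,4-bis(methoxymethoxy)-6-methylphenyl]-2-hydroxy-2,6,10-trimethyldodeca-6,10-dien-3-one, via mixed ketal 18 (not isolated), via allyl vinyl ether 19 (not isolated)
Conditions: 17 (5 equiv), 2,4-dinitrophenol (0.1 equiv), toluene, 110 °C, MeOH distilled off, 24–48 h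
Reagents that add atoms: none
Why: Under the weak acid 2,4-dinitrophenol the C6' hydroxyl of 15 exchanges for one methoxyl of 17 to give mixed ketal 18, which loses methanol to allyl vinyl ether 19; this undergoes a concerted suprafacial [3,3] shift through a chair, forming the C8'–C9' bond, the C6'=C7' alkene and the C10' carbonyl as the C6'–O bond breaks. This is the Johnson–Faulkner ketal Claisen rearrangement, a known reaction of isopropenyl carbinols with this hydroxy ketal. No ring is closed and no stereocentre is created; the only stereochemical element formed is the alkene geometry. The E geometry should follow from the chair in which the C5' chain on C6' is pseudo-equatorial, because an axial chain would clash with the C(CH3)2OH group on the vinyl ether carbon, so both enantiomers of 15 converge on the same E product. The step needs chemoselectivity against ionisation of the allylic carbinol and against loss of the methoxymethyl ethers, which the weakness of the acid, the absence of water and the continuous removal of methanol should secure. The E-C2'=C3' alkene and the arene are spectators, and the product holds every carbon and oxygen of the target.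

Step 11
Reactants: 20 (6E,10E)-12-[2,4-bis(methoxymethoxy)-6-methylphenyl]-2-hydroxy-2,6,10-trimethyldodeca-6,10-dien-3-one
Product: 21 (6E,10E)-12-[2,4-bis(methoxymethoxy)-6-methylphenyl]-2,6,10-trimethyl-2-[(trimethylsilyl)oxy]dodeca-6,10-dien-3-one
Conditions: 1-(trimethylsilyl)imidazole (1.5 equiv), CH2Cl2, rt
Reagents that add atoms: 1-(trimethylsilyl)imidazole, C[Si](C)(C)n1ccnc1
Why: Neutral silyl transfer caps the tertiary hydroxyl, which would otherwise consume the borane and open an uncatalysed reduction path; silyl triflates are avoided because they attack aryl methoxymethyl ethers.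

Step 12
Reactants: 21 (6E,10E)-12-[2,4-bis(methoxymethoxy)-6-methylphenyl]-2,6,10-trimethyl-2-[(trimethylsilyl)oxy]dodeca-6,10-dien-3-one
Product: 22 (3S,6E,10E)-12-[2,4-bis(methoxymethoxy)-6-methylphenyl]-2,6,10-trimethyl-2-[(trimethylsilyl)oxy]dodeca-6,10-dien-3-ol
Conditions: (R)-2-methyl-CBS-oxazaborolidine [(3aR)-1-methyl-3,3-diphenyltetrahydro-1H,3H-pyrrolo[1,2-c][1,3,2]oxazaborole, 0.2 equiv], catecholborane (1.8 equiv), toluene, −78 → −40 °C; MeOH quench, aq NaHCO3 wash
Reagents that add atoms: none
Why: Corey–Bakshi–Shibata reduction: the ketone binds the catalyst boron anti to the bulky C(CH3)2OSiMe3 flank and hydride passes from the nitrogen-bound borane through a six-membered transition state, so the (R)-catalyst should give the (S)-C10' carbinol (the sense known for tert-alkyl alkyl ketones), while catecholborane does not hydroborate the two trisubstituted alkenes at this temperature.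

Step 13
Reactants: 22 (3S,6E,10E)-12-[2,4-bis(methoxymethoxy)-6-methylphenyl]-2,6,10-trimethyl-2-[(trimethylsilyl)oxy]dodeca-6,10-dien-3-ol
Product: 23 4-[(2E,6E,10S)-10,11-dihydroxy-3,7,11-trimethyldodeca-2,6-dien-1-yl]-5-methylbenzene-1,3-diol
Conditions: HCl (0.5 M) in MeOH, 0 °C → rt, stopped at full conversion
Reagents that add atoms: none
Why: Acid-catalysed methanolysis of the two aryl methoxymethyl acetals and of the tertiary silyl ether; dilute acid at room temperature should not ionise the C10' carbinol or protonate the trisubstituted alkenes.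

**Compound list**

1 | 2,4-dihydroxy-6-methylbenzaldehyde | Cc1cc(O)cc(O)c1C=O | starting material
2 | 2,4-bis(methoxymethoxy)-6-methylbenzaldehyde | COCOc1cc(C)c(C=O)c(OCOC)c1 | intermediate
3 | 2-ethenyl-1,5-bis(methoxymethoxy)-3-methylbenzene | COCOc1cc(C)c(C=C)c(OCOC)c1 | intermediate
4 | 9-{2-[2,4-bis(methoxymethoxy)-6-methylphenyl]ethyl}-9-borabicyclo[3.3.1]nonane (alkylborane) | COCOc1cc(C)c(CCB2C3CCCC2CCC3)c(OCOC)c1 | intermediate (not isolated)
5 | 2-[2,4-bis(methoxymethoxy)-6-methylphenyl]ethan-1-ol | COCOc1cc(C)c(CCO)c(OCOC)c1 | intermediate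
6 | [2,4-bis(methoxymethoxy)-6-methylphenyl]acetaldehyde | COCOc1cc(C)c(CC=O)c(OCOC)c1 | intermediate
7 | isopropenylmagnesium bromide | CC(=C)[Mg]Br | starting material
8 | rac-1-[2,4-bis(methoxymethoxy)-6-methylphenyl]-3-methylbut-3-en-2-ol | COCOc1cc(C)c(CC(O)C(C)=C)c(OCOC)c1 | intermediate
9 | triethyl orthoacetate | CCOC(C)(OCC)OCC | starting material
10 | mixed orthoester: 1,1-diethoxyethyl ether of 8 | COCOc1cc(C)c(CC(OC(C)(OCC)OCC)C(C)=C)c(OCOC)c1 | intermediate (not isolated)
11 | ketene acetal: 1-ethoxyethenyl ether of 8 | COCOc1cc(C)c(CC(OC(=C)OCC)C(C)=C)c(OCOC)c1 | intermediate (not isolated)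
12 | ethyl (4E)-6-[2,4-bis(methoxymethoxy)-6-methylphenyl]-4-methylhex-4-enoate | COCOc1cc(C)c(C/C=C(\C)CCC(=O)OCC)c(OCOC)c1 | intermediate
13 | aluminium hemiacetal: O-diisobutylaluminium O-ethyl hemiacetal of aldehyde 14 | COCOc1cc(C)c(C/C=C(\C)CCC(OCC)O[Al](CC(C)C)CC(C)C)c(OCOC)c1 | intermediate (not isolated)
14 | (4E)-6-[2,4-bis(methoxymethoxy)-6-methylphenyl]-4-methylhex-4-enal | COCOc1cc(C)c(C/C=C(\C)CCC=O)c(OCOC)c1 | intermediate
15 | rac-(6E)-8-[2,4-bis(methoxymethoxy)-6-methylphenyl]-2,6-dimethylocta-1,6-dien-3-ol | COCOc1cc(C)c(C/C=C(\C)CCC(O)C(C)=C)c(OCOC)c1 | intermediate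
16 | 3-hydroxy-3-methylbutan-2-one | CC(=O)C(C)(C)O | starting material
17 | 3,3-dimethoxy-2-methylbutan-2-ol | COC(C)(OC)C(C)(C)O | intermediate
18 | mixed ketal: 3-methoxy-2-methyl-3-{[(6E)-8-aryl-2,6-dimethylocta-1,6-dien-3-yl]oxy}butan-2-ol (aryl = 2,4-bis(methoxymethoxy)-6-methylphenyl) | COCOc1cc(C)c(C/C=C(\C)CCC(OC(C)(OC)C(C)(C)O)C(C)=C)c(OCOC)c1 | intermediate (not isolated)
19 | allyl vinyl ether: 2-methyl-3-{[(6E)-8-aryl-2,6-dimethylocta-1,6-dien-3-yl]oxy}but-3-en-2-ol (same aryl) | COCOc1cc(C)c(C/C=C(\C)CCC(OC(=C)C(C)(C)O)C(C)=C)c(OCOC)c1 | intermediate (not isolated)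
20 | (6E,10E)-12-[2,4-bis(methoxymethoxy)-6-methylphenyl]-2-hydroxy-2,6,10-trimethyldodeca-6,10-dien-3-one | COCOc1cc(C)c(C/C=C(\C)CC/C=C(\C)CCC(=O)C(C)(C)O)c(OCOC)c1 | intermediate
21 | (6E,10E)-12-[2,4-bis(methoxymethoxy)-6-methylphenyl]-2,6,10-trimethyl-2-[(trimethylsilyl)oxy]dodeca-6,10-dien-3-one | COCOc1cc(C)c(C/C=C(\C)CC/C=C(\C)CCC(=O)C(C)(C)O[Si](C)(C)C)c(OCOC)c1 | intermediate
22 | (3S,6E,10E)-12-[2,4-bis(methoxymethoxy)-6-methylphenyl]-2,6,10-trimethyl-2-[(trimethylsilyl)oxy]dodeca-6,10-dien-3-ol | COCOc1cc(C)c(C/C=C(\C)CC/C=C(\C)CC[C@H](O)C(C)(C)O[Si](C)(C)C)c(OCOC)c1 | intermediate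
23 | 4-[(2E,6E,10S)-10,11-dihydroxy-3,7,11-trimethyldodeca-2,6-dien-1-yl]-5-methylbenzene-1,3-diol | Cc1cc(O)cc(O)c1C/C=C(\C)CC/C=C(\C)CC[C@H](O)C(C)(C)O | target

**Step count and risks**

Total step count: 13. Longest linear sequence: 12 (steps 1–8 and 10–13; step 9 is a one-step side branch).

Steps most likely to fail:

1. Step 10 (ketal Claisen). The ketal exchange may stall, or the acid may ionise or dehydrate the allylic carbinol faster than the enol ether forms, so that little material enters the rearrangement. The fallback sets out from 15 and comes back at 20. The orthoester Claisen already relied on in step 6 (9, EtCO2H, 140 °C) should give ethyl (4E,8E)-10-[2,4-bis(methoxymethoxy)-6-methylphenyl]-4,8-dimethyldeca-4,8-dienoate F1. Treatment with MeNHOMe·HCl and iPrMgCl in THF at −20 °C converts it to (4E,8E)-10-[2,4-bis(methoxymethoxy)-6-methylphenyl]-N-methoxy-N,4,8-trimethyldeca-4,8-dienamide F2. Isopropenylmagnesium bromide 7 then gives (6E,10E)-12-[2,4-bis(methoxymethoxy)-6-methylphenyl]-2,6,10-trimethyldodeca-1,6,10-trien-3-one F3. Radical hydration of the conjugated alkene alone (Mn(dpm)3, i.e. tris(dipivaloylmethanato)manganese, as catalyst, PhSiH3, O2, iPrOH, then P(OEt)3) places the tertiary hydroxyl alpha to the ketone and delivers 20.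

2. Step 12 (oxazaborolidine reduction). Facial discrimination may be poor, or the silyl ether may be lost so that uncatalysed reduction erodes the enantiomeric purity. The fallback sets out from 20 and comes back at 23, replacing asymmetric catalysis by resolution. NaBH4 in MeOH at 0 °C gives rac-(6E,10E)-12-[2,4-bis(methoxymethoxy)-6-methylphenyl]-2,6,10-trimethyldodeca-6,10-diene-2,3-diol F4. Esterification of the secondary hydroxyl with (S)-2-methoxy-2-phenylacetic acid (DCC, DMAP, CH2Cl2) and chromatographic separation of the diastereomers gives the (3S)-carbinol (S)-2-methoxy-2-phenylacetate F5, its configuration to be assigned by the mandelate shift model. LiOH in THF/MeOH/H2O frees (3S,6E,10E)-12-[2,4-bis(methoxymethoxy)-6-methylphenyl]-2,6,10-trimethyldodeca-6,10-diene-2,3-diol F6, which the conditions of step 13 convert to 23. The other diastereomer can be saponified and reoxidised to 20.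

3. Step 13 (global acid deprotection). The freed C3 phenol may add to the acid-activated C2'=C3' alkene to form a chroman, or formaldehyde equivalents released from the acetals may alkylate the electron-rich ring. The fallback sets out from 22 and comes back at 23, using silyl transfer in place of protic acid. TMSOTf with 2,2'-bipyridyl in CH2Cl2 at 0 °C exchanges both aryl methoxymethyl ethers for silyl ethers and silylates the C10' hydroxyl, giving the tetrakis(trimethylsilyl) ether of 23 F7. Citric acid in MeOH at rt then removes all four silyl groups to give 23.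

**Further compounds**

F1 | step 10 | ethyl (4E,8E)-10-[2,4-bis(methoxymethoxy)-6-methylphenyl]-4,8-dimethyldeca-4,8-dienoate | COCOc1cc(C)c(C/C=C(\C)CC/C=C(\C)CCC(=O)OCC)c(OCOC)c1
F2 | step 10 | (4E,8E)-10-[2,4-bis(methoxymethoxy)-6-methylphenyl]-N-methoxy-N,4,8-trimethyldeca-4,8-dienamide | COCOc1cc(C)c(C/C=C(\C)CC/C=C(\C)CCC(=O)N(C)OC)c(OCOC)c1
F3 | step 10 | (6E,10E)-12-[2,4-bis(methoxymethoxy)-6-methylphenyl]-2,6,10-trimethyldodeca-1,6,10-trien-3-one | COCOc1cc(C)c(C/C=C(\C)CC/C=C(\C)CCC(=O)C(C)=C)c(OCOC)c1
F4 | step 12 | rac-(6E,10E)-12-[2,4-bis(methoxymethoxy)-6-methylphenyl]-2,6,10-trimethyldodeca-6,10-diene-2,3-diol | COCOc1cc(C)c(C/C=C(\C)CC/C=C(\C)CCC(O)C(C)(C)O)c(OCOC)c1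
F5 | step 12 | (3S,6E,10E)-12-[2,4-bis(methoxymethoxy)-6-methylphenyl]-2-hydroxy-2,6,10-trimethyldodeca-6,10-dien-3-yl (S)-2-methoxy-2-phenylacetate | COCOc1cc(C)c(C/C=C(\C)CC/C=C(\C)CC[C@H](OC(=O)[C@@H](OC)c2ccccc2)C(C)(C)O)c(OCOC)c1
F6 | step 12 | (3S,6E,10E)-12-[2,4-bis(methoxymethoxy)-6-methylphenyl]-2,6,10-trimethyldodeca-6,10-diene-2,3-diol | COCOc1cc(C)c(C/C=C(\C)CC/C=C(\C)CC[C@H](O)C(C)(C)O)c(OCOC)c1
F7 | step 13 | tetrakis(trimethylsilyl) ether of 23: {[(3S,6E,10E)-12-{2,4-bis[(trimethylsilyl)oxy]-6-methylphenyl}-2,6,10-trimethyldodeca-6,10-diene-2,3-diyl]bis(oxy)}bis(trimethylsilane) | C[Si](C)(C)Oc1cc(C)c(C/C=C(\C)CC/C=C(\C)CC[C@H](O[Si](C)(C)C)C(C)(C)O[Si](C)(C)C)c(O[Si](C)(C)C)c1
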